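**Retrosynthetic overview**
- Target ⇒ 6,8-dibromo-5,7-dihydroxy-3,4'-dimethoxyflavone: both ring A C–OMe bonds are cut (copper-mediated methoxylation).
- ⇒ 5,7-dihydroxy-3,4'-dimethoxyflavone: both C–Br bonds are cut (bromination at C6 and C8).
- ⇒ phloroglucinol + methyl 2-methoxy-3-(4-methoxyphenyl)-3-oxopropanoate: C4–C4a and O1–C2 are cut (proposed new alkoxy(aroyl)ketene pyrone annulation, which brings in the 3-OMe group).
- ⇒ methyl methoxyacetate + 4-methoxybenzoyl chloride (crossed Claisen condensation).
- Ring order: rings A and B are bought; ring C is the only ring formed (step 2); the two ring A methoxy groups go on last.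

Assumption: the target has no stereocentre or other stereogenic element, so "single enantiomer" is taken to mean the achiral compound itself.

**Step 1**
Reactants: 1 methyl methoxyacetate; 2 4-methoxybenzoyl chloride
Product: 5 methyl 2-methoxy-3-(4-methoxyphenyl)-3-oxopropanoate (racemic at C2, enolisable), via ester lithium enolate 3 (not isolated), via ketoester lithium enolate 4 (not isolated)
Conditions: LiN(SiMe3)2 (2.2 equiv), THF, −78 °C, 40 min; then 2 (1.0 equiv), −78 → 0 °C; aq. HCl
Reagents that add atoms: none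
Why: Crossed Claisen condensation (C-acylation of a preformed ester enolate by an aroyl chloride); the second equivalent of base holds the more acidic product as enolate 4 so it is not acylated again, and the C2 stereocentre, formed racemic, becomes sp2 in step 2.

**Step 2**
Reactants: 5 methyl 2-methoxy-3-(4-methoxyphenyl)-3-oxopropanoate; 6 phloroglucinol (anhydrous)
Product: 9 ermanin (5,7-dihydroxy-3-methoxy-2-(4-methoxyphenyl)-4H-chromen-4-one), via aroyl(methoxy)ketene 7 (not isolated), via methoxy-diketone 8 (not isolated)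
Conditions: Ph2O, 230 °C, N2 sweep; 5 added over 30 min to 6 (1.5 equiv), then 30 min (MeOH and H2O distil out)
Reagents that add atoms: none
Why: Proposed new method: thermal alkoxy(aroyl)ketene pyrone annulation — the chelated enol of 5 expels MeOH through a six-membered transition state to give ketene 7, the ketene carbon is attacked by a ring carbon of the strongly C-nucleophilic, threefold-symmetric phloroglucinol (only one regioisomer possible) to give diketone 8, and an ortho-OH then adds to the anisoyl carbonyl and loses water to close ring C as the hydrogen-bonded 5-hydroxychromone, acid being excluded so that Pechmann-type attack of the arene on the ketone (coumarin formation) is not triggered; the closest known reaction type is the Mentzer thermal condensation of phloroglucinol with aroylacetates bearing H or alkyl at the α-carbon, whereas an α-alkoxy ketoester, which delivers the 3-OMe group directly, has not been used.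

**Step 3**
Reactants: 9 ermanin
Product: 12 dibromoermanin (6,8-dibromo-5,7-dihydroxy-3-methoxy-2-(4-methoxyphenyl)-4H-chromen-4-one), via 8-bromoflavone 10 (not isolated), via 6-bromoflavone 11 (not isolated)
Conditions: NBS (2.05 equiv), DMF, 0 °C → rt, dark, 2 h
Reagents that add atoms: N-bromosuccinimide, O=C1CCC(=O)N1Br
Why: Electrophilic aromatic bromination; C6 and C8, each flanked by two oxygen donors of the phloroglucinol-type ring A, are far more nucleophilic than the anisyl ring (deactivated by conjugation with the pyrone carbonyl) or the fully substituted C2=C3 bond, so two equivalents stop at the dibromide whichever position reacts first.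

**Step 4**
Reactants: 12 dibromoermanin
Product: 15 5,7-dihydroxy-3,6,8-trimethoxy-2-(4-methoxyphenyl)-4H-chromen-4-one, via 8-bromo-6-methoxyflavone 13 (not isolated), via 6-bromo-8-methoxyflavone 14 (not isolated)
Conditions: NaOMe (12 equiv, in MeOH), CuBr (0.3 equiv), DMF, 110 °C, N2, 4 h; then aq. HCl to pH 3
Reagents that add atoms: sodium methoxide, [Na+].[O-]C
Why: Ullmann-type ether synthesis (C–O coupling of aryl bromides with methoxide, monovalent copper as the active species), established on 6,8-dibromo-5,7-dihydroxyflavones; the ionised 5- and 7-OH groups make the pyrone too electron-rich for ring opening by methoxide and are returned as free phenols on acidification.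

**Compound list**
1 | methyl methoxyacetate | COCC(=O)OC | starting material
2 | 4-methoxybenzoyl chloride | COc1ccc(cc1)C(Cl)=O | starting material
3 | lithium 1,2-dimethoxyethen-1-olate (lithium enolate of 1, chelated, O–Li cis to the 2-methoxy group) | [Li+].[O-]/C(OC)=C\OC | intermediate
4 | lithium 2,3-dimethoxy-1-(4-methoxyphenyl)-3-oxoprop-1-en-1-olate (lithium enolate of 5, chelated, O–Li cis to the ester carbonyl) | [Li+].[O-]/C(c1ccc(OC)cc1)=C(\C(=O)OC)OC | intermediate
5 | methyl 2-methoxy-3-(4-methoxyphenyl)-3-oxopropanoate (racemic) | COC(=O)C(OC)C(=O)c1ccc(OC)cc1 | intermediate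
6 | phloroglucinol (benzene-1,3,5-triol) | Oc1cc(O)cc(O)c1 | starting material
7 | 2-methoxy-3-(4-methoxyphenyl)-3-oxoprop-1-en-1-one (4-methoxybenzoyl(methoxy)ketene) | COC(=C=O)C(=O)c1ccc(OC)cc1 | intermediate
8 | 2-methoxy-1-(4-methoxyphenyl)-3-(2,4,6-trihydroxyphenyl)propane-1,3-dione (racemic) | COC(C(=O)c1ccc(OC)cc1)C(=O)c1c(O)cc(O)cc1O | intermediate
9 | ermanin, 5,7-dihydroxy-3-methoxy-2-(4-methoxyphenyl)-4H-chromen-4-one | COc1ccc(cc1)-c1oc2cc(O)cc(O)c2c(=O)c1OC | intermediate
10 | 8-bromo-5,7-dihydroxy-3-methoxy-2-(4-methoxyphenyl)-4H-chromen-4-one | COc1ccc(cc1)-c1oc2c(Br)c(O)cc(O)c2c(=O)c1OC | intermediate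
11 | 6-bromo-5,7-dihydroxy-3-methoxy-2-(4-methoxyphenyl)-4H-chromen-4-one | COc1ccc(cc1)-c1oc2cc(O)c(Br)c(O)c2c(=O)c1OC | intermediate
12 | 6,8-dibromo-5,7-dihydroxy-3-methoxy-2-(4-methoxyphenyl)-4H-chromen-4-one | COc1ccc(cc1)-c1oc2c(Br)c(O)c(Br)c(O)c2c(=O)c1OC | intermediate
13 | 8-bromo-5,7-dihydroxy-3,6-dimethoxy-2-(4-methoxyphenyl)-4H-chromen-4-one | COc1ccc(cc1)-c1oc2c(Br)c(O)c(OC)c(O)c2c(=O)c1OC | intermediate
14 | 6-bromo-5,7-dihydroxy-3,8-dimethoxy-2-(4-methoxyphenyl)-4H-chromen-4-one | COc1ccc(cc1)-c1oc2c(OC)c(O)c(Br)c(O)c2c(=O)c1OC | intermediate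
15 | 5,7-dihydroxy-3,6,8-trimethoxy-2-(4-methoxyphenyl)-4H-chromen-4-one (achiral) | COc1ccc(-c2oc3c(OC)c(O)c(OC)c(O)c3c(=O)c2OC)cc1 | target

**Step count**
Total steps: 4. Longest linear sequence: 4 steps (1 → 5 → 9 → 12 → 15).

**Three steps most likely to fail**

Step 2 (the proposed new annulation). The α-OMe group may slow ketene formation, or the melt may give the isomeric 3-methoxy-4-arylcoumarin or ketene oligomers. The fallback uses known chemistry, sets out from 6 and comes back at 9. Hoesch acylation of 6 with methoxyacetonitrile (ZnCl2, HCl gas, Et2O, 0 °C) precipitates 2-methoxy-1-(2,4,6-trihydroxyphenyl)ethan-1-iminium chloride F1. Boiling water hydrolyses it to 2-methoxy-1-(2,4,6-trihydroxyphenyl)ethan-1-one F2. Allan–Robinson condensation of F2 with 4-methoxybenzoic anhydride and 4-MeOC6H4CO2Na (melt, 180 °C) builds ring C and gives chiefly 5-hydroxy-3-methoxy-2-(4-methoxyphenyl)-4-oxo-4H-chromen-7-yl 4-methoxybenzoate F3. Brief KOH/aq. EtOH hydrolysis of the ester gives 9.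

Step 4 (twofold Ullmann methoxylation). Hydrodebromination or a stalled second substitution at the doubly flanked positions would give inseparable 6-H/8-H flavones. The fallback sets out from 12 and comes back at 15, and replaces the phenoxide/copper approach by a protected substrate and palladium C–O cross-coupling. Benzylation (BnBr, K2CO3, DMF, 70 °C) gives 5,7-bis(benzyloxy)-6,8-dibromo-3-methoxy-2-(4-methoxyphenyl)-4H-chromen-4-one F4. Coupling with MeOH (Pd(OAc)2, tBuBrettPhos, Cs2CO3, toluene/MeOH, 80 °C; zerovalent palladium formed in situ) gives 5,7-bis(benzyloxy)-3,6,8-trimethoxy-2-(4-methoxyphenyl)-4H-chromen-4-one F5. Hydrogenolysis (H2, Pd/C, EtOAc, rt) gives 15.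

Step 1 (crossed Claisen). O-acylation, double acylation or self-condensation of the α-alkoxy ester enolate may erode the yield. The fallback sets out from 2 and comes back at 5, and introduces the methoxy group by carbene O–H insertion instead. Acylation of KO2CCH2CO2Me with 2 (MgCl2, Et3N, MeCN) gives 3-methoxy-2-(4-methoxybenzoyl)-3-oxopropanoic acid F6. On acidification (aq. HCl) it decarboxylates to methyl 3-(4-methoxyphenyl)-3-oxopropanoate F7. Diazo transfer (4-acetamidobenzenesulfonyl azide, Et3N, MeCN) gives methyl 2-diazo-3-(4-methoxyphenyl)-3-oxopropanoate F8. Rh2(OAc)4-catalysed O–H insertion into MeOH (CH2Cl2/MeOH, rt) gives 5.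

**Further compounds**
F1 | step 2 | 2-methoxy-1-(2,4,6-trihydroxyphenyl)ethan-1-iminium chloride | COCC(=[NH2+])c1c(O)cc(O)cc1O.[Cl-]
F2 | step 2 | 2-methoxy-1-(2,4,6-trihydroxyphenyl)ethan-1-one | COCC(=O)c1c(O)cc(O)cc1O
F3 | step 2 | 5-hydroxy-3-methoxy-2-(4-methoxyphenyl)-4-oxo-4H-chromen-7-yl 4-methoxybenzoate | COc1ccc(cc1)C(=O)Oc1cc(O)c2c(c1)oc(-c1ccc(OC)cc1)c(OC)c2=O
F4 | step 4 | 5,7-bis(benzyloxy)-6,8-dibromo-3-methoxy-2-(4-methoxyphenyl)-4H-chromen-4-one | COc1ccc(cc1)-c1oc2c(Br)c(OCc3ccccc3)c(Br)c(OCc3ccccc3)c2c(=O)c1OC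
F5 | step 4 | 5,7-bis(benzyloxy)-3,6,8-trimethoxy-2-(4-methoxyphenyl)-4H-chromen-4-one | COc1ccc(cc1)-c1oc2c(OC)c(OCc3ccccc3)c(OC)c(OCc3ccccc3)c2c(=O)c1OC
F6 | step 1 | 3-methoxy-2-(4-methoxybenzoyl)-3-oxopropanoic acid (racemic) | COC(=O)C(C(O)=O)C(=O)c1ccc(OC)cc1
F7 | step 1 | methyl 3-(4-methoxyphenyl)-3-oxopropanoate | COC(=O)CC(=O)c1ccc(OC)cc1
F8 | step 1 | methyl 2-diazo-3-(4-methoxyphenyl)-3-oxopropanoate | COC(=O)C(=[N+]=[N-])C(=O)c1ccc(OC)cc1
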